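Readings and results were computed on assumed constants; noise was put on by code.

Temperature was what differed among the four flasks, from −40 °C to 50 °C, so I first asked how fast Q goes at each.

| setting | eta | zeta | teal | amber | green | red |
|---|---|---|---|---|---|---|
| Q | 0.15 M | 0.35 M | 0.23 M | 0.23 M | 0.23 M | 0.23 M |
| D | 0.575 M | 0.575 M | 0.575 M | 0.575 M | 0.575 M | 0.575 M |
| temperature | −18 °C | 32 °C | 20 °C | 50 °C | −10 °C | −40 °C |
| remark | run made earlier | run made earlier |  |  |  |  |
| time |  |  | 40 min | 40 min | 40 min | 40 min |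

| run | time / min | E / % | Q / % |
|---|---|---|---|
| eta | 25.0 | 0.6 | 99.4 |
| eta | 50.0 | 0 | 97.3 |
| eta | 80.0 | 0 | 95.1 |
| eta | 90.0 | 0.3 | 96.1 |
| eta | 120 | 0.3 | 94.3 |
| eta | 150 | 1.3 | 93.9 |
| zeta | 2.00 | 20.7 | 27.2 |
| zeta | 4.00 | 40.5 | 7.8 |
| zeta | 6.00 | 49.5 | 2.2 |
| zeta | 8.00 | 52.0 | 0.2 |
| zeta | 12.0 | 53.1 | 0 |
| zeta | 15.0 | 52.4 | 0.3 |

(standard deviation of a reading: 0.5 percentage points)

- the best flask by amount of E, in percent of the Q charged; "all alike" if 1.5 percentage points covers them all (teal / amber / green / red / all alike)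
- amount of E at the end, in percent of the Q charged, teal
- amount of E at the end, in percent of the Q charged, amber
- amount of E at the end, in percent of the Q charged, green
- amount of E at the end, in percent of the Q charged, red

In zeta at 32 °C, Q read 27.2% after 2.00 min, so the first-order constant read there was 0.651 min⁻¹. In eta at −18 °C, Q read 93.9% after 150 min, so the constant read there was 4.20 × 10⁻⁴ min⁻¹, but that reading rests on a loss of 6.10% with a scatter of 0.5 percentage points. I joined the two ends by a straight line in 1/T, which gave an activation energy of 95.1 kJ mol⁻¹.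

So for teal the constant came to 0.140 min⁻¹, and the count of Q lifetimes, constant times time (the Damköhler number of this step), was 5.61. The same count was 210 for amber, 0.0656 for green and 2.44 × 10⁻⁴ for red. But the count speaks of Q and not of E, which forms through J and can go on to X.

The forecast named teal the best flask, with 48% in teal, 12% in amber, 0.5% in green and 0% in red. Of amber it said: “Amber should overcook unless crystals protect E, which is uncertain”.

The flasks gave 48.6% in teal, 0.316% in amber, 0.604% in green and 0% in red, so teal was the best.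

    Q → J (k = 0.00233 s⁻¹, Ea = 95.0 kJ mol⁻¹)
    D + J → E (k = 0.00342 M⁻¹ s⁻¹, Ea = 67.0 kJ mol⁻¹)
    Z ⇌ E, rate k3*(cs3 - [E]) while solid is left; crystals form when [E] > cs3 (solubility = 0.220 M, k = 0.0148 s⁻¹)
    D + E → X (k = 0.00121 M⁻¹ s⁻¹, Ea = 70.0 kJ mol⁻¹)
    (constants at 20 °C)

The count of 5.61 put Q in teal at 0.366%, and teal held 0.37% at 40.0 min. The forecast stood 12 points above amber, which held 3.71% E at 20.0 min and 0.316% at 40.0 min, with X at 99.7% and Z at 0%; the limit of solubility of E made no difference to amber. Red's neighbour at −55 °C had a count of 8.36 × 10⁻⁶, and that flask held >99.9% Q and 0% E.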